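**Retrosynthetic overview**

- The target is cut at C7=C8 (Julia–Kocienski) into a ring A C15 sulfone and a C35 polyenal. The polyenal is cut at C7'=C8' (Horner–Wadsworth–Emmons) into crocetin dialdehyde (C8–C8') and an acyclic C15 phosphonate that carries C2'.
- The strategy rests on ring A: C1 (the CMe2 carbon), C2 (the CH bearing the (E)-4-hydroxy-3-methylbut-2-enyl chain C1''–C4''), C3, C4=C5 (methyl on C5) and C6 (the CH bearing C7). It is a terminal C10 isoprenoid unit alkylated at C2 by a C5 allyl unit and closed between C1 and C6, with the C2 and C6 substituents trans.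
- Key disconnection: C2–C1'' and C1–C6 are made in one operation from neryl acetate and 2-methyl-2-vinyloxirane by an acid-catalysed SN2' alkylation–cyclisation cascade. Ring A is the only ring and is formed in the first step.
- The acyclic end takes C2' from Sharpless epoxidation of prenol and SN2 opening of the epoxide by an allyl copper reagent, the prenyl group from cross-metathesis, and C3'–C7' from a vinylogous Horner–Wadsworth–Emmons reaction.

Key step: step 1

Assumption: crocetin dialdehyde and the C5 phosphonocrotonate are taken as purchased. Locants follow carotenoid numbering (ring C1–C6, chain C7–C15 and C15'–C1', side chain C1''–C4''). All polyene steps are run under argon in dim light.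

**Route**

Step 1
Reactants: 1 neryl acetate, (2Z)-3,7-dimethylocta-2,6-dien-1-yl acetate; 2 2-methyl-2-vinyloxirane (racemic)
Product: 3 [(1R,5S)-5-[(2E)-4-hydroxy-3-methylbut-2-en-1-yl]-2,6,6-trimethylcyclohex-2-en-1-yl]methyl acetate (ring A; carotenoid locants 2S,6R, C2 and C6 substituents trans)
Conditions: confined chiral imidodiphosphorimidate Brønsted acid (IDPi, 5 mol %, enantiomer chosen by screening), 1 (3 equiv), 2 added over 8 h, CH2Cl2/(CF3)3COH 4:1, 4 Å MS, −60 °C
Reagents that add atoms: none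
Why: Proposed new method: the chiral acid protonates the epoxide oxygen of 2 and loosens the tertiary allylic C–O bond, the electron-rich 6,7-alkene of 1 attacks the open vinyl CH2 terminus (SN2') to form C2–C1'' and the E side-chain alkene, the tertiary C1 cation is captured by the Z 2,3-alkene to form C1–C6, and loss of H from C4 to the catalyst anion gives the C4=C5 alkene and returns the acid. The closest known reaction types are electrophile-initiated (proton, halonium, acetal, epoxide) cation–olefin cyclisations of geranyl and neryl esters and SN2' openings of 2-methyl-2-vinyloxirane by carbon nucleophiles; an intermolecular, enantioselective cyclisation started by a vinyl epoxide is not established. Ring A closes by 6-endo-trig attack of C6 on the C1 cation through a chair. C2 is set by the face of the 6,7-alkene that the ion pair attacks inside the chiral pocket (catalyst control, the unproven element), and C6 follows from C2 because the new chain sits equatorial while the Z alkene forces the acetoxymethyl group axial, which gives the trans ring (geranyl acetate would give cis). The step needs SN2' rather than direct opening (hindered tertiary centre against open CH2 terminus), attack by the 6,7-alkene rather than the acetoxy-deactivated 2,3-alkene, and proton loss from C4 rather than from the C5 methyl or C6; excess 1 and slow addition of 2 should hold back epoxide oligomerisation and Meinwald rearrangement.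

Step 2
Reactants: 3 ring A hydroxy acetate
Product: 4 [(1R,5S)-5-[(2E)-4-{[tert-butyl(dimethyl)silyl]oxy}-3-methylbut-2-en-1-yl]-2,6,6-trimethylcyclohex-2-en-1-yl]methyl acetate
Conditions: TBSCl, imidazole, DMF, 0 °C → rt
Reagents that add atoms: tert-butyldimethylsilyl chloride CC(C)(C)[Si](C)(C)Cl
Why: Standard silylation of the unhindered primary allylic alcohol, which leaves the acetate and both stereocentres untouched.

Step 3
Reactants: 4 silyl ether acetate
Product: 5 [(1R,5S)-5-[(2E)-4-{[tert-butyl(dimethyl)silyl]oxy}-3-methylbut-2-en-1-yl]-2,6,6-trimethylcyclohex-2-en-1-yl]methanol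
Conditions: K2CO3 (0.2 equiv), MeOH, rt
Reagents that add atoms: none
Why: Base-catalysed transesterification removes the acetate as methyl acetate while the silyl ether is stable to methanolic carbonate.

Step 4
Reactants: 5 ring A C7 alcohol
Product: 6 5-({[(1R,5S)-5-[(2E)-4-{[tert-butyl(dimethyl)silyl]oxy}-3-methylbut-2-en-1-yl]-2,6,6-trimethylcyclohex-2-en-1-yl]methyl}sulfanyl)-1-phenyl-1H-tetrazole
Conditions: 1-phenyl-1H-tetrazole-5-thiol, PPh3, DIAD, THF, 0 °C → rt
Reagents that add atoms: 1-phenyl-1H-tetrazole-5-thiol Sc1nnnn1-c1ccccc1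
Why: Mitsunobu thioetherification displaces the activated primary C7 oxygen by the acidic thiol in an SN2 reaction that does not touch C6.

Step 5
Reactants: 6 tetrazolyl sulfide
Product: 7 5-({[(1R,5S)-5-[(2E)-4-{[tert-butyl(dimethyl)silyl]oxy}-3-methylbut-2-en-1-yl]-2,6,6-trimethylcyclohex-2-en-1-yl]methyl}sulfonyl)-1-phenyl-1H-tetrazole
Conditions: (NH4)6Mo7O24·4H2O (10 mol %), 30 % H2O2, EtOH, 0 °C → rt
Reagents that add atoms: hydrogen peroxide OO
Why: Molybdate-catalysed peroxide oxidation takes the sulfide to the sulfone much faster than it epoxidises trisubstituted alkenes, and the silyl ether tolerates the conditions.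

Step 6
Reactants: 8 3-methylbut-2-en-1-ol (prenol)
Product: 9 [(2S)-3,3-dimethyloxiran-2-yl]methanol
Conditions: Ti(OiPr)4 (10 mol %), L-(+)-diethyl tartrate (12 mol %), t-BuOOH, 4 Å MS, CH2Cl2, −20 °C; non-aqueous work-up, distillation
Reagents that add atoms: tert-butyl hydroperoxide CC(C)(C)OO
Why: Katsuki–Sharpless asymmetric epoxidation of the allylic alcohol, in which the L-(+)-tartrate complex delivers oxygen to the face that gives the 2S epoxide (the same sense as geraniol to its 2S,3S epoxide).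

Step 7
Reactants: 9 epoxy alcohol
Product: 10 {[(2S)-3,3-dimethyloxiran-2-yl]methoxy}(triethyl)silane
Conditions: TESCl, imidazole, CH2Cl2, 0 °C
Reagents that add atoms: chlorotriethylsilane CC[Si](Cl)(CC)CC
Why: Silylation of the primary alcohol blocks Payne rearrangement in the next step and provides the group that is later oxidised directly to the aldehyde.

Step 8
Reactants: 10 silylated epoxide
Product: 11 (3R)-2-methyl-3-{[(triethylsilyl)oxy]methyl}hex-5-en-2-ol
Conditions: allylMgBr (2 equiv), CuI (10 mol %), THF/Et2O, −40 → 0 °C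
Reagents that add atoms: allylmagnesium bromide C=CC[Mg]Br
Why: Copper-catalysed SN2 opening of the trisubstituted epoxide takes place at the secondary carbon C2', since the tertiary carbon is closed to backside attack, and inversion there turns the 2S epoxide into the R-configured centre that becomes C2'.

Step 9
Reactants: 11 allyl carbinol
Product: 12 (3R)-2,6-dimethyl-3-{[(triethylsilyl)oxy]methyl}hept-5-en-2-ol
Conditions: 2-methylbut-2-ene (excess), second-generation Grubbs catalyst (H2IMes)(PCy3)Cl2Ru=CHPh (3 mol %), CH2Cl2, 40 °C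
Reagents that add atoms: 2-methylbut-2-ene CC=C(C)C
Why: Olefin cross-metathesis of the terminal alkene with an excess of the trisubstituted partner installs the isopropylidene terminus (prenyl group) with loss of propene and without touching the stereocentre.

Step 10
Reactants: 12 prenyl carbinol
Product: 13 (3R)-2,6-dimethyl-2-[(triethylsilyl)oxy]-3-{[(triethylsilyl)oxy]methyl}hept-5-ene
Conditions: TESOTf, 2,6-lutidine, CH2Cl2, −78 → 0 °C
Reagents that add atoms: triethylsilyl trifluoromethanesulfonate CC[Si](CC)(CC)OS(=O)(=O)C(F)(F)F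
Why: The silyl triflate is reactive enough to cap the hindered tertiary alcohol, which must be masked for the later carbanion steps.

Step 11
Reactants: 13 bis-silyl ether
Product: 14 (2S)-5-methyl-2-{2-[(triethylsilyl)oxy]propan-2-yl}hex-4-enal
Conditions: (COCl)2, DMSO, CH2Cl2, −78 → −35 °C; Et3N, −78 °C → rt; used crude
Reagents that add atoms: none
Why: Under Swern conditions a primary triethylsilyl ether is cleaved by the chlorosulfonium salt and oxidised directly to the aldehyde while the hindered tertiary silyl ether is inert; the cold, non-equilibrating conditions should leave the α-centre C2' intact.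

Step 12
Reactants: 14 aldehyde; 15 ethyl (2E)-4-(diethoxyphosphoryl)-3-methylbut-2-enoate
Product: 16 ethyl (2E,4E,6R)-3,9-dimethyl-6-{2-[(triethylsilyl)oxy]propan-2-yl}deca-2,4,8-trienoate
Conditions: LiHMDS, THF/DMPU, −78 → −20 °C
Reagents that add atoms: none
Why: Vinylogous Horner–Wadsworth–Emmons olefination forms C3'=C4' with E selectivity, and addition of the lithium phosphonate anion to the hindered aldehyde should outrun its enolisation, so C2' is kept.

Step 13
Reactants: 16 dienoate
Product: 17 (2E,4E,6R)-3,9-dimethyl-6-{2-[(triethylsilyl)oxy]propan-2-yl}deca-2,4,8-trien-1-ol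
Conditions: DIBAL-H (2.2 equiv), CH2Cl2, −78 °C; Rochelle salt
Reagents that add atoms: none
Why: Hydride reduction of the conjugated ester gives the allylic alcohol by 1,2-reduction only and does not affect the silyl ether or the alkenes.

Step 14
Reactants: 17 dienol
Product: 19 diethyl [(2E,4E,6R)-3,9-dimethyl-6-{2-[(triethylsilyl)oxy]propan-2-yl}deca-2,4,8-trien-1-yl]phosphonate, via dienyl bromide 18 (not isolated)
Conditions: CBr4, PPh3, CH2Cl2, −30 °C; filter, concentrate; P(OEt)3 (neat), 90 °C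
Reagents that add atoms: carbon tetrabromide BrC(Br)(Br)Br (bromine of 18); triethyl phosphite CCOP(OCC)OCC
Why: Appel bromination of the primary allylic alcohol under neutral conditions followed by Michaelis–Arbuzov reaction of the reactive allylic bromide gives the stable, chromatographable phosphonate.

Step 15
Reactants: 19 C15 phosphonate; 20 crocetin dialdehyde (3 equiv)
Product: 21 (2E,4E,6E,8E,10E,12E,14E,16E,18E,20E,22R)-2,6,11,15,19,25-hexamethyl-22-{2-[(triethylsilyl)oxy]propan-2-yl}hexacosa-2,4,6,8,10,12,14,16,18,20,24-undecaenal (C35 polyenal)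
Conditions: NaHMDS, THF, −78 °C; anion added to 20 in THF/CH2Cl2, −78 → 0 °C
Reagents that add atoms: none
Why: Horner–Wadsworth–Emmons olefination with an allylic phosphonate forms C7'=C8' with E selectivity, and inverse addition to an excess of the symmetrical dialdehyde should favour mono-olefination, the unreacted dialdehyde being recovered.

Step 16
Reactants: 7 ring A sulfone (1.3 equiv); 21 C35 polyenal
Product: 22 bis-silyl ether of the target (C4'' O-TBS, C1' O-TES; 2S,6R,2'R, all-E)
Conditions: KHMDS, DME, −78 °C, 30 min; then 21, −78 °C → rt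
Reagents that add atoms: none
Why: Julia–Kocienski olefination, in which the metalated tetrazolyl sulfone adds to the aldehyde and Smiles rearrangement with loss of SO2 and the tetrazolone forms C7=C8; the potassium counter-ion in DME and the bulky β-branched sulfone should favour the E alkene, and C6 carries no acidic hydrogen, so its configuration is kept.

Step 17
Reactants: 22 bis-silyl ether
Product: 23 CNP0409952.2, (2S,6R,2'R)-2-[(2E)-4-hydroxy-3-methylbut-2-en-1-yl]-2'-(3-methylbut-2-en-1-yl)-3',4'-didehydro-1',2'-dihydro-ε,ψ-caroten-1'-ol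
Conditions: TBAF, THF, 0 °C → rt, dark
Reagents that add atoms: none
Why: Fluoride cleaves both the primary tert-butyldimethylsilyl and the tertiary triethylsilyl ether under non-acidic conditions that should leave the polyene and the three stereocentres untouched.

**Compound list**

1 | neryl acetate, (2Z)-3,7-dimethylocta-2,6-dien-1-yl acetate | CC(C)=CCC/C(C)=C\COC(C)=O | starting material
2 | 2-methyl-2-vinyloxirane (racemic) | C=CC1(C)CO1 | starting material
3 | [(1R,5S)-5-[(2E)-4-hydroxy-3-methylbut-2-en-1-yl]-2,6,6-trimethylcyclohex-2-en-1-yl]methyl acetate | CC(=O)OC[C@@H]1C(C)=CC[C@@H](C/C=C(\C)CO)C1(C)C | intermediate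
4 | [(1R,5S)-5-[(2E)-4-{[tert-butyl(dimethyl)silyl]oxy}-3-methylbut-2-en-1-yl]-2,6,6-trimethylcyclohex-2-en-1-yl]methyl acetate | CC(=O)OC[C@@H]1C(C)=CC[C@@H](C/C=C(\C)CO[Si](C)(C)C(C)(C)C)C1(C)C | intermediate
5 | [(1R,5S)-5-[(2E)-4-{[tert-butyl(dimethyl)silyl]oxy}-3-methylbut-2-en-1-yl]-2,6,6-trimethylcyclohex-2-en-1-yl]methanol | OC[C@@H]1C(C)=CC[C@@H](C/C=C(\C)CO[Si](C)(C)C(C)(C)C)C1(C)C | intermediate
6 | 5-({[(1R,5S)-5-[(2E)-4-{[tert-butyl(dimethyl)silyl]oxy}-3-methylbut-2-en-1-yl]-2,6,6-trimethylcyclohex-2-en-1-yl]methyl}sulfanyl)-1-phenyl-1H-tetrazole | C(Sc2nnnn2-c2ccccc2)[C@@H]1C(C)=CC[C@@H](C/C=C(\C)CO[Si](C)(C)C(C)(C)C)C1(C)C | intermediate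
7 | 5-({[(1R,5S)-5-[(2E)-4-{[tert-butyl(dimethyl)silyl]oxy}-3-methylbut-2-en-1-yl]-2,6,6-trimethylcyclohex-2-en-1-yl]methyl}sulfonyl)-1-phenyl-1H-tetrazole | C(S(=O)(=O)c2nnnn2-c2ccccc2)[C@@H]1C(C)=CC[C@@H](C/C=C(\C)CO[Si](C)(C)C(C)(C)C)C1(C)C | intermediate
8 | 3-methylbut-2-en-1-ol (prenol) | CC(C)=CCO | starting material
9 | [(2S)-3,3-dimethyloxiran-2-yl]methanol | OC[C@@H]1OC1(C)C | intermediate
10 | {[(2S)-3,3-dimethyloxiran-2-yl]methoxy}(triethyl)silane | CC[Si](CC)(CC)OC[C@@H]1OC1(C)C | intermediate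
11 | (3R)-2-methyl-3-{[(triethylsilyl)oxy]methyl}hex-5-en-2-ol | C=CC[C@H](CO[Si](CC)(CC)CC)C(C)(C)O | intermediate
12 | (3R)-2,6-dimethyl-3-{[(triethylsilyl)oxy]methyl}hept-5-en-2-ol | CC(C)=CC[C@H](CO[Si](CC)(CC)CC)C(C)(C)O | intermediate
13 | (3R)-2,6-dimethyl-2-[(triethylsilyl)oxy]-3-{[(triethylsilyl)oxy]methyl}hept-5-ene | CC(C)=CC[C@H](CO[Si](CC)(CC)CC)C(C)(C)O[Si](CC)(CC)CC | intermediate
14 | (2S)-5-methyl-2-{2-[(triethylsilyl)oxy]propan-2-yl}hex-4-enal | CC(C)=CC[C@H](C=O)C(C)(C)O[Si](CC)(CC)CC | intermediate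
15 | ethyl (2E)-4-(diethoxyphosphoryl)-3-methylbut-2-enoate | CCOC(=O)/C=C(\C)CP(=O)(OCC)OCC | starting material
16 | ethyl (2E,4E,6R)-3,9-dimethyl-6-{2-[(triethylsilyl)oxy]propan-2-yl}deca-2,4,8-trienoate | CC(C)=CC[C@H](/C=C/C(C)=C/C(=O)OCC)C(C)(C)O[Si](CC)(CC)CC | intermediate
17 | (2E,4E,6R)-3,9-dimethyl-6-{2-[(triethylsilyl)oxy]propan-2-yl}deca-2,4,8-trien-1-ol | CC(C)=CC[C@H](/C=C/C(C)=C/CO)C(C)(C)O[Si](CC)(CC)CC | intermediate
18 | (2E,4E,6R)-1-bromo-3,9-dimethyl-6-{2-[(triethylsilyl)oxy]propan-2-yl}deca-2,4,8-triene | CC(C)=CC[C@H](/C=C/C(C)=C/CBr)C(C)(C)O[Si](CC)(CC)CC | intermediate (not isolated)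
19 | diethyl [(2E,4E,6R)-3,9-dimethyl-6-{2-[(triethylsilyl)oxy]propan-2-yl}deca-2,4,8-trien-1-yl]phosphonate | CC(C)=CC[C@H](/C=C/C(C)=C/CP(=O)(OCC)OCC)C(C)(C)O[Si](CC)(CC)CC | intermediate
20 | crocetin dialdehyde, (2E,4E,6E,8E,10E,12E,14E)-2,6,11,15-tetramethylhexadeca-2,4,6,8,10,12,14-heptaenedial | O=C/C(C)=C/C=C/C(C)=C/C=C/C=C(C)/C=C/C=C(C)/C=O | starting material
21 | (2E,4E,6E,8E,10E,12E,14E,16E,18E,20E,22R)-2,6,11,15,19,25-hexamethyl-22-{2-[(triethylsilyl)oxy]propan-2-yl}hexacosa-2,4,6,8,10,12,14,16,18,20,24-undecaenal | CC(C)=CC[C@H](/C=C/C(C)=C/C=C/C(C)=C/C=C/C(C)=C/C=C/C=C(C)/C=C/C=C(C)/C=O)C(C)(C)O[Si](CC)(CC)CC | intermediate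
22 | bis-silyl ether of the target (C4'' O-tert-butyldimethylsilyl, C1' O-triethylsilyl; 2S,6R,2'R, all-E) | CC(C)=CC[C@H](/C=C/C(C)=C/C=C/C(C)=C/C=C/C(C)=C/C=C/C=C(C)/C=C/C=C(C)/C=C/[C@@H]1C(C)=CC[C@@H](C/C=C(\C)CO[Si](C)(C)C(C)(C)C)C1(C)C)C(C)(C)O[Si](CC)(CC)CC | intermediate
23 | CNP0409952.2, (2S,6R,2'R)-2-[(2E)-4-hydroxy-3-methylbut-2-en-1-yl]-2'-(3-methylbut-2-en-1-yl)-3',4'-didehydro-1',2'-dihydro-ε,ψ-caroten-1'-ol | CC(C)=CC[C@H](/C=C/C(C)=C/C=C/C(C)=C/C=C/C(C)=C/C=C/C=C(C)/C=C/C=C(C)/C=C/[C@@H]1C(C)=CC[C@@H](C/C=C(\C)CO)C1(C)C)C(C)(C)O | target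

**Step count and risks**

Total step count: 17. Longest linear sequence: 12 steps (8 to 23, steps 6–17); the ring A branch is 7 steps (steps 1–5, 16, 17).

Steps most likely to fail:

1. Step 1 (key step). The activated epoxide may be opened directly at the tertiary carbon, rearrange to an aldehyde or oligomerise faster than the alkene of 1 attacks it. The enantioface selection at the 6,7-alkene may be poor. The C5 cation may lose its proton from the methyl group or from C6 instead of C4.
Fallback with known chemistry, setting out from 1 and coming back at 3: Shi epoxidation of 1 (D-fructose-derived ketone, Oxone, K2CO3, MeCN/dimethoxymethane/H2O, 0 °C) is selective for the 6,7-alkene and should give [(2Z)-5-[(2R)-3,3-dimethyloxiran-2-yl]-3-methylpent-2-en-1-yl] acetate F1. Lewis acid epoxy–olefin cyclisation (ZrCl4, CH2Cl2, −78 °C → rt) closes ring A through the same chair, with the Z alkene placing the acetoxymethyl group trans to the new hydroxyl, to give [(1R,5R)-5-hydroxy-2,6,6-trimethylcyclohex-2-en-1-yl]methyl acetate F2. PhOC(S)Cl, pyridine and DMAP give the thionocarbonate [(1R,5R)-2,6,6-trimethyl-5-[(phenoxycarbonothioyl)oxy]cyclohex-2-en-1-yl]methyl acetate F3. Keck radical allylation (allyltributylstannane, AIBN, PhH, 80 °C), in which the allyl group should enter C2 anti to the pseudo-axial acetoxymethyl group at C6, gives [(1R,5R)-2,6,6-trimethyl-5-(prop-2-en-1-yl)cyclohex-2-en-1-yl]methyl acetate F4. Cross-metathesis with methacrolein (second-generation Grubbs catalyst (H2IMes)(PCy3)Cl2Ru=CHPh, CH2Cl2, 40 °C) gives the E enal [(1R,5S)-2,6,6-trimethyl-5-[(2E)-3-methyl-4-oxobut-2-en-1-yl]cyclohex-2-en-1-yl]methyl acetate F5, and Luche reduction (NaBH4, CeCl3·7H2O, MeOH, 0 °C) gives 3.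

2. Step 16. The E/Z selectivity at C7=C8 may be poor with a conjugated aldehyde. The sulfonyl carbanion may instead deprotonate the polyenal at its vinylogous positions, including C2', where loss of the silyloxy group would follow. Smiles rearrangement of the hindered adduct may be slow.
Fallback, setting out from 5 and coming back at 22: Appel bromination (CBr4, PPh3, CH2Cl2, 0 °C) gives tert-butyl{[(2E)-4-[(1S,5R)-5-(bromomethyl)-4,6,6-trimethylcyclohex-3-en-1-yl]-2-methylbut-2-en-1-yl]oxy}dimethylsilane F6. Heating with PPh3 (MeCN, 100 °C, sealed) gives {[(1R,5S)-5-[(2E)-4-{[tert-butyl(dimethyl)silyl]oxy}-3-methylbut-2-en-1-yl]-2,6,6-trimethylcyclohex-2-en-1-yl]methyl}(triphenyl)phosphonium bromide F7. Wittig reaction of its ylide (NaHMDS, THF, −78 °C → rt) with 21, followed by thermal or iodine-catalysed stereomutation of the 7Z isomer as in the classical C10 + C20 + C10 carotenoid assembly, gives 22.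

3. Step 8. The magnesium halide may open the trisubstituted epoxide at the tertiary carbon or rearrange it to a carbonyl compound instead of allowing SN2 attack at C2', or the opening may be too slow.
Fallback, setting out from 8 and coming back at 12 (it replaces steps 6–9): PBr3 (Et2O, 0 °C) converts 8 into 1-bromo-3-methylbut-2-ene F8. (4S)-4-Benzyl-3-(3-methylbut-2-enoyl)-1,3-oxazolidin-2-one F9 is made from (S)-4-benzyl-1,3-oxazolidin-2-one (n-BuLi, 3-methylbut-2-enoyl chloride, THF, −78 °C). Its sodium dienolate (NaHMDS, THF, −78 °C) is alkylated at the α-carbon by F8, on the face away from the benzyl group, to give (4S)-4-benzyl-3-[(2S)-5-methyl-2-(prop-1-en-2-yl)hex-4-enoyl]-1,3-oxazolidin-2-one F10. LiBH4 (Et2O, MeOH, 0 °C) gives (2S)-5-methyl-2-(prop-1-en-2-yl)hex-4-en-1-ol F11. TESCl and imidazole give triethyl{[(2S)-5-methyl-2-(prop-1-en-2-yl)hex-4-en-1-yl]oxy}silane F12. Oxymercuration–demercuration (Hg(OAc)2, THF/H2O; NaBH4, NaOH), which hydrates a 1,1-disubstituted alkene faster than a trisubstituted one, gives 12.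

Further compounds
F1 | step 1 | [(2Z)-5-[(2R)-3,3-dimethyloxiran-2-yl]-3-methylpent-2-en-1-yl] acetate | CC(=O)OC/C=C(C)\CC[C@H]1OC1(C)C
F2 | step 1 | [(1R,5R)-5-hydroxy-2,6,6-trimethylcyclohex-2-en-1-yl]methyl acetate | CC(=O)OC[C@@H]1C(C)=CC[C@@H](O)C1(C)C
F3 | step 1 | [(1R,5R)-2,6,6-trimethyl-5-[(phenoxycarbonothioyl)oxy]cyclohex-2-en-1-yl]methyl acetate | CC(=O)OC[C@@H]1C(C)=CC[C@@H](OC(=S)Oc2ccccc2)C1(C)C
F4 | step 1 | [(1R,5R)-2,6,6-trimethyl-5-(prop-2-en-1-yl)cyclohex-2-en-1-yl]methyl acetate | CC(=O)OC[C@@H]1C(C)=CC[C@@H](CC=C)C1(C)C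
F5 | step 1 | [(1R,5S)-2,6,6-trimethyl-5-[(2E)-3-methyl-4-oxobut-2-en-1-yl]cyclohex-2-en-1-yl]methyl acetate | CC(=O)OC[C@@H]1C(C)=CC[C@@H](C/C=C(\C)C=O)C1(C)C
F6 | step 16 | tert-butyl{[(2E)-4-[(1S,5R)-5-(bromomethyl)-4,6,6-trimethylcyclohex-3-en-1-yl]-2-methylbut-2-en-1-yl]oxy}dimethylsilane | BrC[C@@H]1C(C)=CC[C@@H](C/C=C(\C)CO[Si](C)(C)C(C)(C)C)C1(C)C
F7 | step 16 | {[(1R,5S)-5-[(2E)-4-{[tert-butyl(dimethyl)silyl]oxy}-3-methylbut-2-en-1-yl]-2,6,6-trimethylcyclohex-2-en-1-yl]methyl}(triphenyl)phosphonium bromide | [Br-].C([P+](c2ccccc2)(c2ccccc2)c2ccccc2)[C@@H]1C(C)=CC[C@@H](C/C=C(\C)CO[Si](C)(C)C(C)(C)C)C1(C)C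
F8 | step 8 | 1-bromo-3-methylbut-2-ene | CC(C)=CCBr
F9 | step 8 | (4S)-4-benzyl-3-(3-methylbut-2-enoyl)-1,3-oxazolidin-2-one | CC(C)=CC(=O)N1[C@@H](Cc2ccccc2)COC1=O
F10 | step 8 | (4S)-4-benzyl-3-[(2S)-5-methyl-2-(prop-1-en-2-yl)hex-4-enoyl]-1,3-oxazolidin-2-one | CC(C)=CC[C@H](C(=O)N1[C@@H](Cc2ccccc2)COC1=O)C(C)=C
F11 | step 8 | (2S)-5-methyl-2-(prop-1-en-2-yl)hex-4-en-1-ol | CC(C)=CC[C@H](CO)C(C)=C
F12 | step 8 | triethyl{[(2S)-5-methyl-2-(prop-1-en-2-yl)hex-4-en-1-yl]oxy}silane | CC(C)=CC[C@H](CO[Si](CC)(CC)CC)C(C)=C
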